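**Retrosynthetic overview**

- Feature: the carbocycle has a single sp3 atom, the quaternary C8 (prenyl and C10 acid chain), set between the enolic C7–OH carbon and the pyran-oxygen-bearing C8a. With C5 (keto), C6 (benzoyl) and C4a=C8a it is a benzoylphloroglucinol 2,2-dimethylchromene held in its enol-triketone form, so a flat chromene diphenol becomes the core by one dearomatizing C-prenylation at C8.
- Disconnection 1 (last C–C bond): C8–CH2 of the prenyl group, by ligand-controlled Pd-catalysed allylic alkylation of the fully substituted chromene diphenol with prenyl acetate; ester hydrolysis ends the route.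
- Disconnection 2: C8–CH2 of the acid chain, by Negishi coupling of an 8-iodochromene diacetate with the alkylzinc from a chiral primary iodide.
- Disconnection 3: the chain stereocenter and isopropenyl group, by Evans deconjugative α-alkylation of a senecioyl oxazolidinone with a γ-bromotiglate (E-enoate from a stabilised Wittig reaction).
- Ring order: the benzene ring is bought (2,4,6-trihydroxybenzophenone), the pyran ring is closed first with prenal (condensation, oxa-6π closure), no later ring is formed, and the carbocycle is dearomatized last.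

Key step: step 12

Assumption: the enol form drawn for the target is taken as one of the interconverting enol tautomers of the triketone; the (R,R) ligand antipode is written in step 12 provisionally, and the antipode matched to the chain stereocenter is to be fixed by running both.

**Route**

Step 1
Reactants: 1 2,4,6-trihydroxybenzophenone; 2 3-methylbut-2-enal (prenal)
Product: 4 6-benzoyl-5,7-dihydroxy-2,2-dimethyl-2H-chromene, via ortho-quinone methide 3 (not isolated)
Conditions: ethylenediammonium diacetate (EDDA, 20 mol %), 2 (1.1 equiv), toluene, 100 °C; chromatographic removal of the angular 8-benzoyl isomer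
Reagents that add atoms: none
Why: Amine-catalysed Knoevenagel-type condensation at a free ring carbon gives the 1-oxatriene, which closes by oxa-6π electrocyclization; the non-chelated hydroxyl para to the benzoyl group should be favoured as the ring oxygen, giving the linear 6-benzoyl chromene.

Step 2
Reactants: 4 6-benzoyl-5,7-dihydroxy-2,2-dimethyl-2H-chromene
Product: 5 6-benzoyl-5,7-dihydroxy-8-iodo-2,2-dimethyl-2H-chromene
Conditions: NIS (1.0 equiv), CH2Cl2, –20 to 0 °C, dark
Reagents that add atoms: N-iodosuccinimide, O=C1CCC(=O)N1I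
Why: Electrophilic aromatic iodination goes to the only free ring position, C8, which is activated by the ortho hydroxyl, the ortho ether oxygen and the para hydroxyl and should react faster than the pyran double bond at low temperature.

Step 3
Reactants: 5 6-benzoyl-5,7-dihydroxy-8-iodo-2,2-dimethyl-2H-chromene
Product: 6 6-benzoyl-8-iodo-2,2-dimethyl-2H-chromene-5,7-diyl diacetate
Conditions: Ac2O (3 equiv), pyridine, DMAP (cat.), CH2Cl2, 0 °C to rt
Reagents that add atoms: acetic anhydride, CC(=O)OC(C)=O
Why: DMAP-catalysed O-acetylation masks both acidic phenols so that they can neither protonate the organozinc nor bind palladium in the coupling.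

Step 4
Reactants: 7 (S)-4-benzyl-2-oxazolidinone; 8 3-methylbut-2-enoyl chloride
Product: 10 (S)-4-benzyl-3-(3-methylbut-2-enoyl)oxazolidin-2-one, via lithiated oxazolidinone 9 (not isolated)
Conditions: n-BuLi (1.0 equiv), THF, –78 °C; then 8, –78 to 0 °C
Reagents that add atoms: none
Why: N-acylation of the lithiated oxazolidinone with the acid chloride is the standard preparation of Evans imides and avoids the vinylketene pathway that amine bases open with this acid chloride.

Step 5
Reactants: 11 methyl 2-(triphenylphosphoranylidene)propanoate; 12 glycolaldehyde dimer (1,4-dioxane-2,5-diol)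
Product: 14 methyl (E)-4-hydroxy-2-methylbut-2-enoate, via glycolaldehyde monomer 13 (not isolated)
Conditions: 12 (0.55 equiv), CH2Cl2, 40 °C
Reagents that add atoms: none
Why: Wittig olefination of the monomer released from the dimer on warming with a stabilised ylide should give the E-trisubstituted enoate, the free hydroxyl being tolerated.

Step 6
Reactants: 14 methyl (E)-4-hydroxy-2-methylbut-2-enoate
Product: 15 methyl (E)-4-bromo-2-methylbut-2-enoate
Conditions: CBr4, PPh3, CH2Cl2, 0 °C
Reagents that add atoms: carbon tetrabromide, BrC(Br)(Br)Br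
Why: Appel bromination converts the primary allylic alcohol into the bromide by SN2 displacement on the alkoxyphosphonium ion under neutral conditions, leaving the enoate geometry untouched.

Step 7
Reactants: 10 (S)-4-benzyl-3-(3-methylbut-2-enoyl)oxazolidin-2-one; 15 methyl (E)-4-bromo-2-methylbut-2-enoate
Product: 17 methyl (2E,5S)-5-{[(4S)-4-benzyl-2-oxo-1,3-oxazolidin-3-yl]carbonyl}-2,6-dimethylhepta-2,6-dienoate, via sodium dienolate 16 (not isolated)
Conditions: NaN(SiMe3)2 (1.05 equiv), THF, –78 °C; then 15 (1.5 equiv), –78 to –40 °C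
Reagents that add atoms: none
Why: Evans deconjugative alkylation: γ-deprotonation gives the chelated Z(O)-sodium dienolate, which reacts at its α-carbon with the allylic bromide on the face away from the benzyl group, so the isopropenyl group and the 5S stereocenter are created together.

Step 8
Reactants: 17 methyl (2E,5S)-5-{[(4S)-4-benzyl-2-oxo-1,3-oxazolidin-3-yl]carbonyl}-2,6-dimethylhepta-2,6-dienoate
Product: 18 methyl (2E,5S)-5-(hydroxymethyl)-2,6-dimethylhepta-2,6-dienoate
Conditions: LiBH4 (1.2 equiv), MeOH (1.2 equiv), Et2O, 0 °C; aqueous NH4Cl quench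
Reagents that add atoms: none
Why: Reductive cleavage of the imide by LiBH4/MeOH attacks the activated exocyclic imide carbonyl much faster than the conjugated trisubstituted methyl ester, releasing the auxiliary and removing the epimerizable α-acyl position.

Step 9
Reactants: 18 methyl (2E,5S)-5-(hydroxymethyl)-2,6-dimethylhepta-2,6-dienoate
Product: 19 methyl (2E,5S)-5-(iodomethyl)-2,6-dimethylhepta-2,6-dienoate
Conditions: I2, PPh3, imidazole, CH2Cl2, 0 °C to rt
Reagents that add atoms: iodine, [I][I]
Why: Appel-type iodination (Garegg–Samuelsson conditions) gives the primary iodide by SN2 at CH2, one carbon away from the stereocenter, which is not involved.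

Step 10
Reactants: 19 methyl (2E,5S)-5-(iodomethyl)-2,6-dimethylhepta-2,6-dienoate; 6 6-benzoyl-8-iodo-2,2-dimethyl-2H-chromene-5,7-diyl diacetate
Product: 21 methyl (2E,5R)-5-[(5,7-diacetoxy-6-benzoyl-2,2-dimethyl-2H-chromen-8-yl)methyl]-2,6-dimethylhepta-2,6-dienoate, via alkylzinc iodide 20 (not isolated)
Conditions: zinc dust (activated with 1,2-dibromoethane and TMSCl), LiCl, THF, 40 °C; then 6, Pd(OAc)2 (5 mol %), SPhos (10 mol %), THF, 25 to 50 °C
Reagents that add atoms: none
Why: LiCl-promoted zinc insertion into the primary C–I bond followed by Negishi sp3–sp2 cross-coupling, where the bulky dialkylbiarylphosphine should speed oxidative addition at the hindered C8–I bond and reductive elimination ahead of β-hydride elimination; the stereocenter is β to zinc and untouched (the descriptor changes to R by priority only).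

Step 11
Reactants: 21 methyl (2E,5R)-5-[(5,7-diacetoxy-6-benzoyl-2,2-dimethyl-2H-chromen-8-yl)methyl]-2,6-dimethylhepta-2,6-dienoate
Product: 22 methyl (2E,5R)-5-[(6-benzoyl-5,7-dihydroxy-2,2-dimethyl-2H-chromen-8-yl)methyl]-2,6-dimethylhepta-2,6-dienoate
Conditions: K2CO3 (2 equiv), degassed MeOH, 0 °C to rt; then cold 1 M HCl to pH 5
Reagents that add atoms: none
Why: Methanolysis (transesterification) of the two activated aryl acetates frees the phenols, while the methyl enoate can only exchange methoxide for methoxide.

Step 12
Reactants: 22 methyl (2E,5R)-5-[(6-benzoyl-5,7-dihydroxy-2,2-dimethyl-2H-chromen-8-yl)methyl]-2,6-dimethylhepta-2,6-dienoate; 23 prenyl acetate (3-methylbut-2-en-1-yl acetate)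
Product: 25 methyl (2E,5R)-5-{[(8S)-6-benzoyl-7-hydroxy-2,2-dimethyl-8-(3-methylbut-2-en-1-yl)-5-oxo-5,8-dihydro-2H-chromen-8-yl]methyl}-2,6-dimethylhepta-2,6-dienoate, via caesium phenoxide 24 (not isolated)
Conditions: Pd2(dba)3·CHCl3 (2.5 mol %), (R,R)-DACH-phenyl Trost ligand [(1R,2R)-N,N'-bis(2-diphenylphosphinobenzoyl)cyclohexane-1,2-diamine, 7.5 mol %], Cs2CO3 (1.1 equiv), 23 (1.3 equiv), degassed THF, 0 °C to rt; pH 5 buffer work-up
Reagents that add atoms: none
Why: Proposed new method: Oxidative ionisation of 23 by the zerovalent palladium–ligand complex gives a cationic (1,1-dimethyl-π-allyl)palladium species, whose less substituted CH2 end is captured from outside the coordination sphere by C8 of the delocalised phenoxide 24, which turns the benzene ring into the enolised cyclohexadienone; O-prenyl ethers formed on the way should be re-ionised by the catalyst and drain into the C-alkylated vinylogous acid. The closest known reaction types are Tsuji–Trost dearomative allylation and prenylation of acylphloroglucinols and catalytic asymmetric allylic dearomatization of phenols and naphthols as prochiral nucleophiles, but ligand-controlled face selection on a fully substituted chromene acylphloroglucinol has not been shown. No ring is closed in this step; only the C8–CH2 bond forms. The new quaternary stereocenter at C8 is set by the chiral pocket of the diamide bisphosphine ligand, which must tell the C7–O flank from the C8a–O (pyran) flank of the planar nucleophile; because the chain stereocenter is already present the two outcomes are diastereomers, so the matched ligand antipode is found by running both and a minor epimer can be removed by chromatography. Site selectivity for C8 over C6, C4a and oxygen should follow because C6 carries the benzoyl group, attack at C4a would break the chromene conjugation and O-allylation is reversible, and linear over reverse prenylation follows from the steric demand of the forming quaternary carbon.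

Step 13
Reactants: 25 methyl (2E,5R)-5-{[(8S)-6-benzoyl-7-hydroxy-2,2-dimethyl-8-(3-methylbut-2-en-1-yl)-5-oxo-5,8-dihydro-2H-chromen-8-yl]methyl}-2,6-dimethylhepta-2,6-dienoate
Product: 26 (2E,5R)-5-{[(8S)-6-benzoyl-7-hydroxy-2,2-dimethyl-8-(3-methylbut-2-en-1-yl)-5-oxo-5,8-dihydro-2H-chromen-8-yl]methyl}-2,6-dimethylhepta-2,6-dienoic acid (CNP0333091.1)
Conditions: LiOH·H2O (5 equiv), THF/H2O 3:1, rt to 40 °C; then cold 1 M HCl to pH 3
Reagents that add atoms: lithium hydroxide, [Li+].[OH-] (its oxygen becomes the acid OH)
Why: Saponification of the methyl enoate; the vinylogous acid of the core is deprotonated first and its delocalised enolate should resist retro-Claisen cleavage, while neither stereocenter (one quaternary, one non-activated allylic CH) can epimerize.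

**Compound list**

1 | 2,4,6-trihydroxybenzophenone | O=C(c1ccccc1)c1c(O)cc(O)cc1O | starting material
2 | 3-methylbut-2-enal (prenal) | CC(C)=CC=O | starting material
3 | ortho-quinone methide (1-oxatriene) from condensation of 1 with 2 | CC(C)=CC=C1C(=O)C=C(O)C(C(=O)c2ccccc2)=C1O | intermediate
4 | 6-benzoyl-5,7-dihydroxy-2,2-dimethyl-2H-chromene | CC1(C)C=Cc2c(O1)cc(O)c(C(=O)c1ccccc1)c2O | intermediate
5 | 6-benzoyl-5,7-dihydroxy-8-iodo-2,2-dimethyl-2H-chromene | CC1(C)C=Cc2c(O1)c(I)c(O)c(C(=O)c1ccccc1)c2O | intermediate
6 | 6-benzoyl-8-iodo-2,2-dimethyl-2H-chromene-5,7-diyl diacetate | CC1(C)C=Cc2c(O1)c(I)c(OC(C)=O)c(C(=O)c1ccccc1)c2OC(C)=O | intermediate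
7 | (S)-4-benzyl-2-oxazolidinone | O=C1N[C@@H](Cc2ccccc2)CO1 | starting material
8 | 3-methylbut-2-enoyl chloride | CC(C)=CC(=O)Cl | starting material
9 | lithium salt of (S)-4-benzyl-2-oxazolidinone | [Li]N1C(=O)OC[C@@H]1Cc1ccccc1 | intermediate
10 | (S)-4-benzyl-3-(3-methylbut-2-enoyl)oxazolidin-2-one | CC(C)=CC(=O)N1C(=O)OC[C@@H]1Cc1ccccc1 | intermediate
11 | methyl 2-(triphenylphosphoranylidene)propanoate | COC(=O)C(C)=P(c1ccccc1)(c1ccccc1)c1ccccc1 | starting material
12 | glycolaldehyde dimer (1,4-dioxane-2,5-diol) | OC1COC(O)CO1 | starting material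
13 | glycolaldehyde | O=CCO | intermediate
14 | methyl (E)-4-hydroxy-2-methylbut-2-enoate | OC/C=C(\C)C(=O)OC | intermediate
15 | methyl (E)-4-bromo-2-methylbut-2-enoate | BrC/C=C(\C)C(=O)OC | intermediate
16 | sodium Z(O)-dienolate of 10 | [Na+].C=C(C)/C=C(\[O-])N1C(=O)OC[C@@H]1Cc1ccccc1 | intermediate
17 | methyl (2E,5S)-5-{[(4S)-4-benzyl-2-oxo-1,3-oxazolidin-3-yl]carbonyl}-2,6-dimethylhepta-2,6-dienoate | C=C(C)[C@H](C/C=C(\C)C(=O)OC)C(=O)N1C(=O)OC[C@@H]1Cc1ccccc1 | intermediate
18 | methyl (2E,5S)-5-(hydroxymethyl)-2,6-dimethylhepta-2,6-dienoate | C=C(C)[C@H](C/C=C(\C)C(=O)OC)CO | intermediate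
19 | methyl (2E,5S)-5-(iodomethyl)-2,6-dimethylhepta-2,6-dienoate | C=C(C)[C@H](C/C=C(\C)C(=O)OC)CI | intermediate
20 | [(2S,4E)-5-(methoxycarbonyl)-2-(prop-1-en-2-yl)hex-4-en-1-yl]zinc iodide (19 with CH2ZnI in place of CH2I) | C=C(C)[C@H](C/C=C(\C)C(=O)OC)C[Zn]I | intermediate
21 | methyl (2E,5R)-5-[(5,7-diacetoxy-6-benzoyl-2,2-dimethyl-2H-chromen-8-yl)methyl]-2,6-dimethylhepta-2,6-dienoate | C=C(C)[C@H](C/C=C(\C)C(=O)OC)Cc1c(OC(C)=O)c(C(=O)c2ccccc2)c(OC(C)=O)c2c1OC(C)(C)C=C2 | intermediate
22 | methyl (2E,5R)-5-[(6-benzoyl-5,7-dihydroxy-2,2-dimethyl-2H-chromen-8-yl)methyl]-2,6-dimethylhepta-2,6-dienoate | C=C(C)[C@H](C/C=C(\C)C(=O)OC)Cc1c(O)c(C(=O)c2ccccc2)c(O)c2c1OC(C)(C)C=C2 | intermediate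
23 | prenyl acetate | CC(=O)OCC=C(C)C | starting material
24 | caesium 7-phenoxide of 22 | [Cs+].C=C(C)[C@H](C/C=C(\C)C(=O)OC)Cc1c([O-])c(C(=O)c2ccccc2)c(O)c2c1OC(C)(C)C=C2 | intermediate
25 | methyl (2E,5R)-5-{[(8S)-6-benzoyl-7-hydroxy-2,2-dimethyl-8-(3-methylbut-2-en-1-yl)-5-oxo-5,8-dihydro-2H-chromen-8-yl]methyl}-2,6-dimethylhepta-2,6-dienoate | C=C(C)[C@H](C/C=C(\C)C(=O)OC)C[C@@]1(CC=C(C)C)C(O)=C(C(=O)c2ccccc2)C(=O)C2=C1OC(C)(C)C=C2 | intermediate
26 | (2E,5R)-5-{[(8S)-6-benzoyl-7-hydroxy-2,2-dimethyl-8-(3-methylbut-2-en-1-yl)-5-oxo-5,8-dihydro-2H-chromen-8-yl]methyl}-2,6-dimethylhepta-2,6-dienoic acid (CNP0333091.1) | C=C(C)[C@H](C/C=C(\C)C(=O)O)C[C@@]1(CC=C(C)C)C(O)=C(C(=O)c2ccccc2)C(=O)C2=C1OC(C)(C)C=C2 | target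

**Step count**

Total: 13 steps. Longest linear sequence: 9 steps (steps 5, 6, 7, 8, 9, 10, 11, 12, 13).

**Steps most likely to fail**

1. Step 12 (the step carrying the new-method label). The ligand pocket may discriminate poorly between the two faces of the planar C8 nucleophile, and O-prenylation that does not drain to carbon or attack through the tertiary allyl terminus may compete. Fallback, known chemistry, setting out from 22: uncatalysed alkylative dearomatization of the lupulone type with prenyl bromide and NaOMe in MeOH at 0 °C. This is established for fully substituted acylphloroglucinols and should give C-prenylation at C8 without face control. It would deliver 25 together with its C8 epimer, methyl (2E,5R)-5-{[(8R)-6-benzoyl-7-hydroxy-2,2-dimethyl-8-(3-methylbut-2-en-1-yl)-5-oxo-5,8-dihydro-2H-chromen-8-yl]methyl}-2,6-dimethylhepta-2,6-dienoate F1. The two are diastereomers and would be separated by chromatography; the route is rejoined at 25.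

2. Step 10. Oxidative addition and transmetalation at the doubly ortho-oxygenated C8–I bond may be slow, so that protodezincation, β-hydride elimination from the alkylpalladium or reduction of the aryl iodide takes over; zinc insertion may also stall. Fallback, setting out from 19 and 6: copper-catalysed borylation of the primary iodide (CuI, PPh3, LiOMe, B2pin2, DMF, rt) to methyl (2E,5S)-2,6-dimethyl-5-[(4,4,5,5-tetramethyl-1,3,2-dioxaborolan-2-yl)methyl]hepta-2,6-dienoate F2. This is followed by B-alkyl Suzuki–Miyaura coupling with 6 [Pd(OAc)2, RuPhos, K3PO4, toluene/H2O, 80 °C]. The aqueous base is expected to cleave the two aryl acetates as well, so the coupling should deliver the diphenol directly (any remaining acetate being removed with K2CO3/MeOH), and the route is rejoined at 22.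

3. Step 7. The bromoenoate may act as a Michael acceptor or as a carbon acid toward the dienolate (conjugate addition followed by cyclopropane closure, or γ-deprotonation), and some γ-alkylation may occur. Fallback, setting out from 10: alkylation of the same sodium dienolate with allyl bromide, a well-behaved electrophile, to (S)-4-benzyl-3-[(S)-2-(prop-1-en-2-yl)pent-4-enoyl]oxazolidin-2-one F3. Cross-metathesis of its monosubstituted alkene with excess methyl methacrylate (second-generation Hoveyda–Grubbs catalyst, CH2Cl2, 40 °C) should then build the E-trisubstituted enoate, with the hindered isopropenyl group as a spectator, and the route is rejoined at 17.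

Further compounds
F1 | step 12 | methyl (2E,5R)-5-{[(8R)-6-benzoyl-7-hydroxy-2,2-dimethyl-8-(3-methylbut-2-en-1-yl)-5-oxo-5,8-dihydro-2H-chromen-8-yl]methyl}-2,6-dimethylhepta-2,6-dienoate | C=C(C)[C@H](C/C=C(\C)C(=O)OC)C[C@]1(CC=C(C)C)C(O)=C(C(=O)c2ccccc2)C(=O)C2=C1OC(C)(C)C=C2
F2 | step 10 | methyl (2E,5S)-2,6-dimethyl-5-[(4,4,5,5-tetramethyl-1,3,2-dioxaborolan-2-yl)methyl]hepta-2,6-dienoate | C=C(C)[C@H](C/C=C(\C)C(=O)OC)CB1OC(C)(C)C(C)(C)O1
F3 | step 7 | (S)-4-benzyl-3-[(S)-2-(prop-1-en-2-yl)pent-4-enoyl]oxazolidin-2-one | C=C(C)[C@H](CC=C)C(=O)N1C(=O)OC[C@@H]1Cc1ccccc1
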